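**Plan**

Retrosynthesis: take off the O8 ester and the silyl groups; cut C6–C7 together with the lactone O–C12 bond (intramolecular 2-(alkoxycarbonyl)allylation of an enal) to the open-chain epoxy bromo-enal 26; cut the acrylate unit at C7=C11 (Morita–Baylis–Hillman), the 1,10-oxirane (Sharpless epoxidation) and C1=C10 (cross-metathesis) to lactone 6 and diene 14.
Forward order: the C1–C6 piece 14 and the C7–C10/C14 piece 6 are joined at C1=C10; the oxirane is made on the open chain; the acrylate unit is attached at C7; the ten-membered carbocycle is closed last, and the lactone forms in the same flask from the alkoxide just made.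
Enabling feature: the C6–C7 bond is shared by the carbocycle and the lactone; O–C6 is allylic to the (Z)-C4=C5 alkene and C7 carries the C11(=C13H2)–C12(=O)O unit. This is the retron of a 2-(alkoxycarbonyl)allyl metal adding to an enal, and it is the bond that germacrene biosynthesis forms (C1–C10 of farnesyl diphosphate).
Stereochemistry: C8 from (S)-glycidol; C3 from Brown allylation; C1/C10 from Sharpless epoxidation of the (E)-allylic alcohol; 4Z from Still–Gennari olefination; C6 and C7 in the key step (syn addition through a chair, face fixed by C8); the side-chain centre from (R)-2-methylbutanoic acid.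

Key step: step 19

Remark: the structure is read as a (4Z)-germacranolide with a cis-fused 6,12-lactone (H6 and H7 cis), a 1,10-oxirane with C2 and C9 cis, and an (R)-2-methylbutanoate on O8; germacrane locants C1–C15 are used for all intermediates (TBS = tert-butyldimethylsilyl, TES = triethylsilyl, PMB = 4-methoxybenzyl, DMB = 3,4-dimethoxybenzyl).

**Route**

Step 1
Reactants: 1 (S)-glycidol
Product: 2 (2R)-2-{[(3,4-dimethoxybenzyl)oxy]methyl}oxirane
Conditions: NaH, Bu4NI (cat.), THF/DMF, 0 °C → rt
Reagents that add atoms: 3,4-dimethoxybenzyl bromide, COc1ccc(CBr)cc1OC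
Why: Williamson etherification of the glycidol alkoxide leaves the stereocentre untouched (the descriptor changes from S to R only through the CIP priorities), and the DMB group is chosen because DDQ removes it later in the presence of a PMB ether.

Step 2
Reactants: 2 DMB glycidyl ether; 3 triethyl phosphonoacetate
Product: 4 diethyl [(5R)-5-{[(3,4-dimethoxybenzyl)oxy]methyl}-2-oxooxolan-3-yl]phosphonate (both C3 epimers)
Conditions: NaH, toluene, 0 → 100 °C; then aq. NH4Cl
Reagents that add atoms: none
Why: The phosphonoacetate anion opens the epoxide at its terminal CH2 (SN2, future C9) and the C8 alkoxide lactonises onto the ethyl ester, a known epoxide-to-phosphonolactone annulation that does not touch C8.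

Step 3
Reactants: 4 phosphonolactone; 5 formaldehyde (37 % aqueous)
Product: 6 (5R)-5-{[(3,4-dimethoxybenzyl)oxy]methyl}-3-methylideneoxolan-2-one
Conditions: K2CO3, THF/H2O, rt
Reagents that add atoms: none
Why: Horner–Wadsworth–Emmons methylenation with formaldehyde is the standard route from α-phosphono lactones to α-methylene lactones.

Step 4
Reactants: 7 [(4-methoxybenzyl)oxy]acetaldehyde; 8 ethyl 2-[bis(2,2,2-trifluoroethoxy)phosphoryl]propanoate
Product: 9 ethyl (2Z)-4-[(4-methoxybenzyl)oxy]-2-methylbut-2-enoate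
Conditions: KN(SiMe3)2, 18-crown-6, THF, −78 °C
Reagents that add atoms: none
Why: Still–Gennari olefination with the bis(trifluoroethyl) phosphonate gives the (Z)-trisubstituted enoate under kinetic control, which fixes the 4Z geometry of the target.

Step 5
Reactants: 9 (Z)-enoate
Product: 10 (2Z)-4-[(4-methoxybenzyl)oxy]-2-methylbut-2-en-1-ol
Conditions: iBu2AlH, CH2Cl2, −78 °C; aq. potassium sodium tartrate
Reagents that add atoms: none
Why: 1,2-Reduction of the enoate by iBu2AlH leaves the Z alkene and the PMB ether intact.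

Step 6
Reactants: 10 (Z)-allylic alcohol
Product: 11 (2Z)-4-[(4-methoxybenzyl)oxy]-2-methylbut-2-enal
Conditions: MnO2, CH2Cl2, rt; used at once
Reagents that add atoms: none
Why: MnO2 oxidises the allylic alcohol under neutral conditions, so the (Z)-enal should not isomerise.

Step 7
Reactants: 11 (Z)-enal; 12 (−)-B-allyldiisopinocampheylborane, made from (+)-α-pinene
Product: 13 (4S,5Z)-7-[(4-methoxybenzyl)oxy]-5-methylhepta-1,5-dien-4-ol (C3 = S)
Conditions: Et2O, −78 °C; then NaOH, H2O2, 0 °C → rt
Reagents that add atoms: none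
Why: Brown allylation delivers the allyl group through a chair six-membered transition state to the Si face of the aldehyde under control of the isopinocampheyl groups, which should set C3 as S, and the low temperature protects the Z enal.

Step 8
Reactants: 13 homoallylic alcohol
Product: 14 TBS ether of 13 (C3–OTBS)
Conditions: TBSCl, imidazole, DMF, rt
Reagents that add atoms: tert-butyldimethylsilyl chloride, CC(C)(C)[Si](C)(C)Cl
Why: Standard silylation of a secondary allylic alcohol.

Step 9
Reactants: 14 diene; 6 α-methylene lactone (3 equiv)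
Product: 15 (3E,5R)-3-[(3S,4Z)-3-(TBSO)-6-(PMBO)-4-methylhex-4-en-1-ylidene]-5-[(DMBO)methyl]oxolan-2-one
Conditions: second-generation Hoveyda–Grubbs catalyst [RuCl2(H2IMes)(=CH–C6H4-2-OiPr)] (5 mol %), 2,6-dichloro-1,4-benzoquinone (10 mol %), CH2Cl2, 40 °C
Reagents that add atoms: none
Why: Cross-metathesis of a terminal alkene with an α-methylene-γ-butyrolactone is a known route to (E)-α-alkylidene lactones (alkyl group anti to the carbonyl, so C2 ends cis to C9); the trisubstituted C4=C5 alkene is too hindered to take part and the quinone suppresses migration of the exocyclic double bond.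

Step 10
Reactants: 15 alkylidene lactone
Product: 16 (2R,4E,7S,8Z)-7-(TBSO)-1-(DMBO)-4-(hydroxymethyl)-10-(PMBO)-8-methyldeca-4,8-dien-2-ol (C14-OH and C8-OH free)
Conditions: iBu2AlH (4 equiv), CH2Cl2, −78 → 0 °C; aq. potassium sodium tartrate
Reagents that add atoms: none
Why: iBu2AlH reduces the conjugated lactone by 1,2-addition to the ene-1,4-diol without changing the alkene geometry.

Step 11
Reactants: 16 diol
Product: 17 (1R,10R)-epoxy diol (oxirane at C1–C10, C2 and C9 cis)
Conditions: Ti(OiPr)4, D-(−)-diethyl tartrate, tBuOOH, 4 Å molecular sieves, CH2Cl2, −20 °C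
Reagents that add atoms: tert-butyl hydroperoxide, CC(C)(C)OO
Why: Sharpless asymmetric epoxidation is directed by the C14 allylic alcohol to C1=C10 only (C4=C5 has no free allylic hydroxyl), D-(−)-tartrate should give the (1R,10R) oxirane, and syn addition to the E alkene keeps C2 and C9 cis.

Step 12
Reactants: 17 epoxy diol
Product: 19 C14-OTBS C8-OTES bis-silyl ether of 17, via C14 mono-TBS ether 18 (not isolated)
Conditions: TBSCl (1.05 equiv), imidazole, CH2Cl2, 0 °C; then TESCl, DMAP (cat.), rt
Reagents that add atoms: tert-butyldimethylsilyl chloride, CC(C)(C)[Si](C)(C)Cl; triethylsilyl chloride, CC[Si](CC)(CC)Cl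
Why: The primary C14 hydroxyl is silylated much faster than the secondary C8 hydroxyl, so the two alcohols receive different silyl groups in one flask, and the more labile TES group on O8 can be removed selectively after ring closure.

Step 13
Reactants: 19 bis-silyl ether
Product: 20 C7 primary alcohol (DMB removed; PMB, TBS, TES and oxirane kept)
Conditions: DDQ (1.1 equiv), CH2Cl2/pH 7 phosphate buffer, 0 °C
Reagents that add atoms: none
Why: DDQ oxidises the more electron-rich DMB ether faster than the PMB ether, and the buffer keeps the medium neutral for the oxirane and the silyl ethers.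

Step 14
Reactants: 20 primary alcohol
Product: 21 C7 aldehyde (α-triethylsilyloxy aldehyde)
Conditions: Dess–Martin periodinane, NaHCO3, CH2Cl2, 0 °C → rt
Reagents that add atoms: none
Why: Buffered Dess–Martin oxidation gives α-silyloxy aldehydes without epimerisation at C8.

Step 15
Reactants: 21 aldehyde; 22 methyl acrylate (excess, as solvent)
Product: 23 Morita–Baylis–Hillman adduct (methyl 2-methylidene-3-hydroxy ester; both C7 carbinol epimers)
Conditions: DABCO (1 equiv), neat, rt
Reagents that add atoms: none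
Why: Morita–Baylis–Hillman reaction of an activated α-oxygenated aldehyde; the new C7 carbinol centre forms as a mixture, which does not matter because step 16 removes it.

Step 16
Reactants: 23 Morita–Baylis–Hillman adduct
Product: 24 (Z)-2-(bromomethyl)alk-2-enoate (C7=C11, C8 cis to CH2Br)
Conditions: N-bromosuccinimide, Me2S, CH2Cl2, −20 → 0 °C
Reagents that add atoms: N-bromosuccinimide, O=C1CCC(=O)N1Br
Why: The hydroxyl is activated as an alkoxysulfonium ion (Corey–Kim-type reagent) and bromide attacks C13 in an SN2′ sense, which should give the (Z)-bromide as is usual for such adducts.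

Step 17
Reactants: 24 allylic bromide
Product: 25 C6 allylic alcohol (PMB removed)
Conditions: DDQ (1.5 equiv), CH2Cl2/pH 7 phosphate buffer, rt
Reagents that add atoms: none
Why: Oxidative cleavage of a PMB ether by DDQ tolerates allylic bromides, silyl ethers and the oxirane.

Step 18
Reactants: 25 allylic alcohol
Product: 26 (Z)-enal bromide (C6 aldehyde, 4Z; cyclisation substrate)
Conditions: MnO2, CH2Cl2, rt
Reagents that add atoms: none
Why: MnO2 oxidises only the allylic alcohol and should leave the allylic bromide and the Z geometry untouched.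

Step 19
Reactants: 26 (Z)-enal bromide
Product: 28 tris-silylated cis-fused germacranolide, via macrocyclic hydroxy ester 27 (not isolated)
Conditions: CrCl2 (8 equiv), THF/DMF, rt, slow addition of 26 (final 2 mM); aqueous work-up
Reagents that add atoms: none
Why: Two equivalents of CrCl2 reduce the allylic bromide to a 2-(methoxycarbonyl)allyl chromium species (trivalent chromium), which adds through its γ-carbon C7 to the tethered C6 aldehyde in a chair six-membered (Zimmerman–Traxler) transition state, and the chromium alkoxide of 27 then attacks the neighbouring methyl ester and expels methoxide. The closest known reaction type is the intramolecular Nozaki–Hiyama–Kishi (Barbier-type) allylation of enals by 2-(bromomethyl)alk-2-enoates used to close ten-membered germacranolide rings, and it is the laboratory counterpart of the C1–C10 cyclisation of farnesyl diphosphate. The carbocycle closes by 10-exo-trig attack on the C6 carbonyl (SE2′ at the allyl unit, so C11=C13 becomes exocyclic) and the lactone by 5-exo-trig acyl substitution of O6 on C12. C6 and C7 are set together: the γ-substituent C8 is cis to the CH2–Cr carbon and sits axial in the chair, which should give the syn homoallylic alkoxide and hence the cis-fused lactone (H6/H7 cis) needed here; the configuration of C7 relative to C8 is set by the allylic stereocentre, whose C–H eclipses C7=C11 (allylic 1,3-strain with C13) while the C8–C9 bond lies anti to the forming bond and the silyloxy group points outward. The step needs γ- over α-attack (innate to allyl chromium reagents), ring closure over oligomerisation (high dilution, helped by the Z C4=C5 alkene and the cis-oxirane, which bend the chain), retention of the Z enal (neutral, rt) and no 1,4-elimination or lactonisation at O8 (hence a silyl ether, not an ester, at C8).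

Step 20
Reactants: 28 tris-silylated lactone
Product: 29 C8 alcohol (O3-TBS and O14-TBS kept)
Conditions: PPTS, MeOH/CH2Cl2, 0 °C
Reagents that add atoms: none
Why: Acid-catalysed methanolysis removes a secondary TES ether far faster than TBS ethers, so only O8 is exposed.

Step 21
Reactants: 29 C8 alcohol; 30 (R)-2-methylbutanoic acid
Product: 31 C8 (R)-2-methylbutanoate, O3/O14 bis-TBS ether
Conditions: DCC, DMAP, CH2Cl2, 0 °C → rt
Reagents that add atoms: none
Why: Steglich esterification of the C8 alcohol; the α-stereocentre of this simple aliphatic acid should not epimerise under these conditions.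

Step 22
Reactants: 31 bis-TBS ester
Product: 32 target (CNP0356520.2)
Conditions: Bu4NF, AcOH (1:1), THF, 0 °C → rt
Reagents that add atoms: none
Why: Buffered fluoride cleaves both TBS ethers under near-neutral conditions, which avoids acid-induced attack of the freed 3-hydroxyl on the 1,10-oxirane and base damage to the α-methylene lactone and the ester.

**Compound list**

1 | (S)-glycidol | OC[C@H]1CO1 | starting material
2 | (2R)-2-{[(3,4-dimethoxybenzyl)oxy]methyl}oxirane | COc1ccc(COC[C@H]2CO2)cc1OC | intermediate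
3 | triethyl phosphonoacetate | CCOC(=O)CP(=O)(OCC)OCC | starting material
4 | diethyl [(5R)-5-{[(3,4-dimethoxybenzyl)oxy]methyl}-2-oxooxolan-3-yl]phosphonate | CCOP(=O)(OCC)C1C[C@H](COCc2ccc(OC)c(OC)c2)OC1=O | intermediate
5 | formaldehyde | C=O | starting material
6 | (5R)-5-{[(3,4-dimethoxybenzyl)oxy]methyl}-3-methylideneoxolan-2-one | C=C1C[C@H](COCc2ccc(OC)c(OC)c2)OC1=O | intermediate
7 | [(4-methoxybenzyl)oxy]acetaldehyde | COc1ccc(COCC=O)cc1 | starting material
8 | ethyl 2-[bis(2,2,2-trifluoroethoxy)phosphoryl]propanoate | CCOC(=O)C(C)P(=O)(OCC(F)(F)F)OCC(F)(F)F | starting material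
9 | ethyl (2Z)-4-[(4-methoxybenzyl)oxy]-2-methylbut-2-enoate | COc1ccc(COC/C=C(/C)C(=O)OCC)cc1 | intermediate
10 | (2Z)-4-[(4-methoxybenzyl)oxy]-2-methylbut-2-en-1-ol | COc1ccc(COC/C=C(/C)CO)cc1 | intermediate
11 | (2Z)-4-[(4-methoxybenzyl)oxy]-2-methylbut-2-enal | COc1ccc(COC/C=C(/C)C=O)cc1 | intermediate
12 | (−)-B-allyldiisopinocampheylborane | C=CCB([C@@H]1C[C@@H]2C[C@H]([C@H]1C)C2(C)C)[C@@H]1C[C@@H]2C[C@H]([C@H]1C)C2(C)C | starting material
13 | (4S,5Z)-7-[(4-methoxybenzyl)oxy]-5-methylhepta-1,5-dien-4-ol | COc1ccc(COC/C=C(/C)[C@@H](O)CC=C)cc1 | intermediate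
14 | TBS ether of 13 | COc1ccc(COC/C=C(/C)[C@@H](O[Si](C)(C)C(C)(C)C)CC=C)cc1 | intermediate
15 | (E)-alkylidene lactone (3S, 8R, 4Z, C2 cis to C9) | COc1ccc(COC/C=C(/C)[C@@H](O[Si](C)(C)C(C)(C)C)C/C=C2\C[C@H](COCc3ccc(OC)c(OC)c3)OC2=O)cc1 | intermediate
16 | open-chain diol (3S, 8R; C14-OH and C8-OH free) | COc1ccc(COC/C=C(/C)[C@@H](O[Si](C)(C)C(C)(C)C)C/C=C(/CO)C[C@@H](O)COCc2ccc(OC)c(OC)c2)cc1 | intermediate
17 | (1R,3S,8R,10R)-epoxy diol | COc1ccc(COC/C=C(/C)[C@@H](O[Si](C)(C)C(C)(C)C)C[C@H]2O[C@@]2(CO)C[C@@H](O)COCc3ccc(OC)c(OC)c3)cc1 | intermediate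
18 | C14 mono-TBS ether of 17 | COc1ccc(COC/C=C(/C)[C@@H](O[Si](C)(C)C(C)(C)C)C[C@H]2O[C@@]2(CO[Si](C)(C)C(C)(C)C)C[C@@H](O)COCc3ccc(OC)c(OC)c3)cc1 | intermediate
19 | C14-OTBS, C8-OTES bis-silyl ether of 17 | COc1ccc(COC/C=C(/C)[C@@H](O[Si](C)(C)C(C)(C)C)C[C@H]2O[C@@]2(CO[Si](C)(C)C(C)(C)C)C[C@@H](O[Si](CC)(CC)CC)COCc3ccc(OC)c(OC)c3)cc1 | intermediate
20 | C7 primary alcohol | COc1ccc(COC/C=C(/C)[C@@H](O[Si](C)(C)C(C)(C)C)C[C@H]2O[C@@]2(CO[Si](C)(C)C(C)(C)C)C[C@@H](O[Si](CC)(CC)CC)CO)cc1 | intermediate
21 | C7 aldehyde | COc1ccc(COC/C=C(/C)[C@@H](O[Si](C)(C)C(C)(C)C)C[C@H]2O[C@@]2(CO[Si](C)(C)C(C)(C)C)C[C@@H](O[Si](CC)(CC)CC)C=O)cc1 | intermediate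
22 | methyl acrylate | C=CC(=O)OC | starting material
23 | Morita–Baylis–Hillman adduct (C7 epimers) | COc1ccc(COC/C=C(/C)[C@@H](O[Si](C)(C)C(C)(C)C)C[C@H]2O[C@@]2(CO[Si](C)(C)C(C)(C)C)C[C@@H](O[Si](CC)(CC)CC)C(O)C(=C)C(=O)OC)cc1 | intermediate
24 | (Z)-2-(bromomethyl)enoate, C6-OPMB | COc1ccc(COC/C=C(/C)[C@@H](O[Si](C)(C)C(C)(C)C)C[C@H]2O[C@@]2(CO[Si](C)(C)C(C)(C)C)C[C@@H](O[Si](CC)(CC)CC)/C=C(/C(=O)OC)CBr)cc1 | intermediate
25 | C6 allylic alcohol | OC/C=C(/C)[C@@H](O[Si](C)(C)C(C)(C)C)C[C@H]1O[C@@]1(CO[Si](C)(C)C(C)(C)C)C[C@@H](O[Si](CC)(CC)CC)/C=C(/C(=O)OC)CBr | intermediate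
26 | (Z)-enal bromide | O=C/C=C(/C)[C@@H](O[Si](C)(C)C(C)(C)C)C[C@H]1O[C@@]1(CO[Si](C)(C)C(C)(C)C)C[C@@H](O[Si](CC)(CC)CC)/C=C(/C(=O)OC)CBr | intermediate
27 | macrocyclic hydroxy ester (C6-OH, C7 bearing the methyl acrylate unit; configuration as in 28) | O[C@H]1/C=C(/C)[C@@H](O[Si](C)(C)C(C)(C)C)C[C@H]2O[C@@]2(CO[Si](C)(C)C(C)(C)C)C[C@@H](O[Si](CC)(CC)CC)[C@H]1C(=C)C(=O)OC | intermediate
28 | cis-fused germacranolide, O3-TBS, O14-TBS, O8-TES (spatial arrangement at C1, C3, C6, C7, C8, C10 as in 32) | C=C1C(=O)O[C@H]2/C=C(/C)[C@@H](O[Si](C)(C)C(C)(C)C)C[C@H]3O[C@@]3(CO[Si](C)(C)C(C)(C)C)C[C@@H](O[Si](CC)(CC)CC)[C@@H]12 | intermediate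
29 | C8 alcohol, O3/O14 bis-TBS | C=C1C(=O)O[C@H]2/C=C(/C)[C@@H](O[Si](C)(C)C(C)(C)C)C[C@H]3O[C@@]3(CO[Si](C)(C)C(C)(C)C)C[C@@H](O)[C@@H]12 | intermediate
30 | (R)-2-methylbutanoic acid | CC[C@@H](C)C(=O)O | starting material
31 | C8 (R)-2-methylbutanoate, O3/O14 bis-TBS | C=C1C(=O)O[C@H]2/C=C(/C)[C@@H](O[Si](C)(C)C(C)(C)C)C[C@H]3O[C@@]3(CO[Si](C)(C)C(C)(C)C)C[C@@H](OC(=O)[C@H](C)CC)[C@@H]12 | intermediate
32 | CNP0356520.2 | C=C1C(=O)O[C@H]2/C=C(/C)[C@@H](O)C[C@H]3O[C@@]3(CO)C[C@@H](OC(=O)[C@H](C)CC)[C@@H]12 | target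

**Count and risks**

Total steps: 22. Longest linear sequence: 19 steps (steps 4–8, then 9–22); the east piece needs steps 1–3 before step 9.

Step 19 (key ring closure). What may go wrong: oligomerisation instead of ring closure, reductive 1,4-elimination of the C8 silyloxy group from the allyl chromium species, or attack on the wrong face of C7 (poor facial selectivity relative to C8). Fallback, changing from reductive metalation to a preformed neutral allylboron reagent: bromide 24 is borylated with bis(pinacolato)diboron, Pd2(dba)3 and KOAc to the γ-substituted 2-(methoxycarbonyl)allyl pinacolboronate F1; DDQ removes the PMB group to give the allylic alcohol F2; MnO2 gives the (Z)-enal boronate F3; heating dilute F3 in toluene should trigger intramolecular allylboration through the same chair arrangement, and the O-boryl adduct lactonises with loss of the boron group to rejoin the route at 28.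

Step 15 (Morita–Baylis–Hillman reaction). What may go wrong: very slow addition to the hindered α-silyloxy aldehyde, and during the long reaction time migration of the TES group to the new C7 hydroxyl or attack of that hydroxyl on the oxirane. Fallback, changing from amine catalysis to a stoichiometric vinyl-metal addition: [1-(methoxycarbonyl)vinyl]diisobutylaluminium F4, made in the flask from methyl propiolate, iBu2AlH and N-methylmorpholine N-oxide in THF at 0 °C, is added to aldehyde 21 at low temperature and should give the same adduct 23 within minutes.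

Step 13 (DMB removal). What may go wrong: loss of the oxirane, because the freed C7 hydroxyl can open it at C10 in a 5-exo fashion to a tetrahydrofuran under traces of acid (the hydroquinone from DDQ, silica gel); the same liability persists in 23. Fallback, postponing the epoxidation until C7 no longer carries a hydroxyl: diol 16 is silylated twice (TESCl, imidazole) to the bis(triethylsilyl) ether F5; DDQ gives the primary alcohol F6; Dess–Martin oxidation gives the aldehyde F7; the Morita–Baylis–Hillman reaction gives the adduct F8; N-bromosuccinimide/Me2S gives the bromide F9; PPTS in MeOH at −20 °C removes only the primary allylic TES group to give the allylic alcohol F10; Sharpless epoxidation with D-(−)-diethyl tartrate gives the epoxy alcohol F11; silylation with TBSCl and imidazole rejoins the route at 24.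

**Further compounds**

F1 | step 19 | allyl pinacolboronate (Bpin in place of Br in 24) | COc1ccc(COC/C=C(/C)[C@@H](O[Si](C)(C)C(C)(C)C)C[C@H]2O[C@@]2(CO[Si](C)(C)C(C)(C)C)C[C@@H](O[Si](CC)(CC)CC)/C=C(/C(=O)OC)CB3OC(C)(C)C(C)(C)O3)cc1
F2 | step 19 | C6 allylic alcohol of the boronate | OC/C=C(/C)[C@@H](O[Si](C)(C)C(C)(C)C)C[C@H]1O[C@@]1(CO[Si](C)(C)C(C)(C)C)C[C@@H](O[Si](CC)(CC)CC)/C=C(/C(=O)OC)CB1OC(C)(C)C(C)(C)O1
F3 | step 19 | (Z)-enal boronate | O=C/C=C(/C)[C@@H](O[Si](C)(C)C(C)(C)C)C[C@H]1O[C@@]1(CO[Si](C)(C)C(C)(C)C)C[C@@H](O[Si](CC)(CC)CC)/C=C(/C(=O)OC)CB1OC(C)(C)C(C)(C)O1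
F4 | step 15 | [1-(methoxycarbonyl)vinyl]diisobutylaluminium | C=C(C(=O)OC)[Al](CC(C)C)CC(C)C
F5 | step 13 | C14,C8-bis(triethylsilyl) ether of 16 | COc1ccc(COC/C=C(/C)[C@@H](O[Si](C)(C)C(C)(C)C)C/C=C(/CO[Si](CC)(CC)CC)C[C@@H](O[Si](CC)(CC)CC)COCc2ccc(OC)c(OC)c2)cc1
F6 | step 13 | C7 primary alcohol (no oxirane) | COc1ccc(COC/C=C(/C)[C@@H](O[Si](C)(C)C(C)(C)C)C/C=C(/CO[Si](CC)(CC)CC)C[C@@H](O[Si](CC)(CC)CC)CO)cc1
F7 | step 13 | C7 aldehyde (no oxirane) | COc1ccc(COC/C=C(/C)[C@@H](O[Si](C)(C)C(C)(C)C)C/C=C(/CO[Si](CC)(CC)CC)C[C@@H](O[Si](CC)(CC)CC)C=O)cc1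
F8 | step 13 | Morita–Baylis–Hillman adduct (no oxirane) | COc1ccc(COC/C=C(/C)[C@@H](O[Si](C)(C)C(C)(C)C)C/C=C(/CO[Si](CC)(CC)CC)C[C@@H](O[Si](CC)(CC)CC)C(O)C(=C)C(=O)OC)cc1
F9 | step 13 | (Z)-allylic bromide, C14-OTES (no oxirane) | COc1ccc(COC/C=C(/C)[C@@H](O[Si](C)(C)C(C)(C)C)C/C=C(/CO[Si](CC)(CC)CC)C[C@@H](O[Si](CC)(CC)CC)/C=C(/C(=O)OC)CBr)cc1
F10 | step 13 | C14 allylic alcohol bromide | COc1ccc(COC/C=C(/C)[C@@H](O[Si](C)(C)C(C)(C)C)C/C=C(/CO)C[C@@H](O[Si](CC)(CC)CC)/C=C(/C(=O)OC)CBr)cc1
F11 | step 13 | (1R,10R)-epoxy alcohol bromide | COc1ccc(COC/C=C(/C)[C@@H](O[Si](C)(C)C(C)(C)C)C[C@H]2O[C@@]2(CO)C[C@@H](O[Si](CC)(CC)CC)/C=C(/C(=O)OC)CBr)cc1
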